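If a plateau stops short of the charge, the first question is what the shortfall follows.

| setting | north-west | west | flask |
|---|---|---|---|
| solid substrate | 0.14 M | 0.22 M | 0.10 M |
| partner | 3 equiv | 3 equiv | 3.00 equiv |
| remark | run made earlier | run made earlier |  |
| time |  |  | 12 min |

| run | time / min | target / % | dissolved substrate / % |
|---|---|---|---|
| north-west | 0.833 | 35.9 | 16.2 |
| north-west | 2.00 | 87.2 | 8.9 |
| north-west | 4.00 | 94.9 | 0.7 |
| north-west | 10.0 | 95.0 | 0 |
| west | 0.833 | 27.6 | 8.5 |
| west | 2.00 | 71.2 | 9.7 |
| west | 4.00 | 93.5 | 0 |
| west | 10.0 | 95.5 | 0 |

(readings scatter by 0.5 percentage points)

- given per volume of solution although it is solid: solid substrate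
- the numbers in the tables scatter with a standard deviation of 0.5 percentage points
- at the start none of the solid substrate is in solution
- dissolved substrate means what is dissolved; the solid is not counted in it

- winter: doubling the solubility of the solid substrate, all else as stated
- midnight: doubling the amount of partner, all else as stated
- noon: doubling the dissolution coefficient of the solid substrate, all else as stated

1. amount of target at 12 min, in percent of the solid substrate charged
2. concentration of dissolved substrate in solution at 3.0 min, in percent of saturation
3. the change that raises the amount of target at 12 min, in percent of the solid substrate charged most ("none" if none brings more than 2 percentage points) (winter / midnight / noon / none)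
4. amount of target at 12 min, in percent of the solid substrate charged, after winter

At 10.0 min the north-west and west plateaus differed by 0.5 percentage points, against a scatter of 0.5 points, although the charges were 0.14 M and 0.22 M. Both runs had 3 equiv of partner, so I assumed that the missing substrate went by a rival step competing with partner, and froze c(partner) at its charge. My carried quantity follows from that:

shortfall of the plateau × equivalents of partner = 0.142 equiv

This product is the shortfall constant, a selectivity factor in plain form. I then turned the settings by hand, one after the other.

Winter: solubility does not enter the constant, so I kept the target of this flask at

95.3%

Noon: the dissolution coefficient does not enter it either, so I reckoned no change.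

Midnight: the shortfall falls to half, a gain of

2.4 points

That is thinly above the 2 points needed, so I named midnight.

The forecast gave 95% (93.5% to 96%), 1% of saturation at 3.0 min (0.2% to 4%), 95% after winter (93.5% to 96.2%) and none as the best change: “so the ceiling looks fixed, not kinetic”. We agreed on the target and parted on the best change.

The flask gave 95.2%, 2.66% of saturation at 3.0 min, and 95.5% after winter. The best change was midnight, with gains of 0.29 points for winter, 0.23 points for noon and 2.7 points for midnight.

    solid substrate ⇌ dissolved substrate, rate k1*(cs1 - [dissolved substrate]) while solid is left; crystals form when [dissolved substrate] > cs1 (solubility = 0.0750 M, k = 0.0264 /s)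
    dissolved substrate + partner → target (k = 0.153 /M/s)
    dissolved substrate + target → side product (k = 0.0147 /M/s)
    partner → decomposed reagent (k = 0.00173 /s)
    2 solid substrate → homo dimer (k = 2.34 × 10⁻⁴ /M/s)

In this flask the half-life of dissolved substrate on the path to target was 0.58 min at 3.80 min, short against 12 min. At 12.0 min this flask held 95.2% of target beside 4.65% of side product and 0.101% of homo dimer, each of these last two percentages counting the two substrate units that its molecule holds; the constant had put the midnight gain at 2.4 points, and the flask gave 2.7 points. For the neighbour with 0.750 equiv of partner, the constant gives 81.1%, more target than that charge can make, so the freeze cannot hold there. That neighbour gave 43.0%, with 31.4% of side product and 0.50% of its partner left.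

(The readings come from a simulation for substances that don't exist, noise included.)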